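The route rests on opening the benzene ring of the tetrahydroisoquinoline at C4a–C5. In that ring C4a, C6 and C8 alternate, so it is read as a folded 1,3,5-triketone. C4a is the carbonyl of a cis-2,6-dimethyl-4-piperidone (C1, N2, C3, C4). C8 and C6 lie in a side chain on C8a, and the terminal CH2, C5, already bears naphthalene carbon C8'. One base-induced aldol condensation joins C5 to C4a, loses water and aromatises. This delivers the 6,8-dihydroxy ring and the crowded biaryl bond without cross-coupling. The precursor is an N-methoxycarbonyl piperidone carrying a 4-naphthyl-3-oxobutanoyl group at C8a.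

Key step: step 15

Assumption: the SMILES fixes C1 (R) and C3 (S) but not the sense of the hindered C5–C8' axis, so the route aims at the (1R,3S) compound, and the two atropo-diastereomers expected from the ring closure would be separated by chromatography at the carbamate or amine stage if only one is wanted.

Design notes:
- **No free δ-amino β-diketone.** Such an amine would condense with its own distal carbonyl to a six-membered enaminone before it could meet an external aldehyde. The enaminone ring is therefore made on purpose, and the C1 methyl group and the C8–C7 unit are added to it in one conjugate addition–aldol step.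
- **The piperidone core is meso.** cis-2,6-Dimethyl-4-piperidone has no absolute configuration of its own. That information lies only in which α-carbon is acylated, so the enolate has to be formed on one side and trapped at once.
- **Amide, not aldehyde.** The naphthyl C2 unit enters at the amide oxidation level. This avoids a labile, easily enolised arylacetaldehyde and saves an oxidation on the sensitive triketone.

**Fragment 1: naphthylacetic amide**

Step 1
Reactants: 1 2-bromo-5-methoxybenzaldehyde; 2 diethyl succinate
Product: 3 (E)-4-(2-bromo-5-methoxyphenyl)-3-(ethoxycarbonyl)but-3-enoic acid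
Conditions: NaOEt, EtOH, reflux; then aq. HCl
Reagents that add atoms: none
Why: Stobbe condensation: the succinate enolate adds to the aldehyde, the alkoxide lactonises onto the far ester, and base-induced ring opening gives the half-ester with the aryl group trans to CO2Et, the geometry the next ring closure needs.

Step 2
Reactants: 3 (E)-4-(2-bromo-5-methoxyphenyl)-3-(ethoxycarbonyl)but-3-enoic acid
Product: 5 ethyl 4-acetoxy-8-bromo-5-methoxynaphthalene-2-carboxylate, via free naphthol 4 (not isolated)
Conditions: Ac2O, NaOAc, reflux
Reagents that add atoms: acetic anhydride, CC(=O)OC(C)=O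
Why: Activation of the acid by Ac2O triggers an intramolecular Friedel–Crafts acylation at the only free position ortho to the side chain (the other is blocked by bromine, and the site is activated by the adjacent methoxy group), and the naphthol formed by enolisation is acetylated in the same pot.

Step 3
Reactants: 5 ethyl 4-acetoxy-8-bromo-5-methoxynaphthalene-2-carboxylate
Product: 6 5-bromo-3-(hydroxymethyl)-8-methoxynaphthalen-1-ol
Conditions: LiAlH4, THF, 0 °C
Reagents that add atoms: none
Why: Hydride reduction with LiAlH4 turns the ethyl ester into the primary alcohol and cleaves the aryl acetate in the same operation, while the aryl bromide is inert at 0 °C.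

Step 4
Reactants: 6 5-bromo-3-(hydroxymethyl)-8-methoxynaphthalen-1-ol
Product: 7 (8-bromo-4,5-dimethoxynaphthalen-2-yl)methanol
Conditions: MeI, K2CO3, acetone, reflux
Reagents that add atoms: iodomethane, CI
Why: Williamson ether synthesis: carbonate deprotonates only the naphthol, so methylation is selective for the phenolic oxygen and the benzylic alcohol stays free.

Step 5
Reactants: 7 (8-bromo-4,5-dimethoxynaphthalen-2-yl)methanol
Product: 9 1-bromo-4,5-dimethoxy-7-methylnaphthalene, via benzylic mesylate 8 (not isolated)
Conditions: MsCl, Et3N, THF, 0 °C; then LiBHEt3, 0 °C to rt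
Reagents that add atoms: methanesulfonyl chloride, CS(=O)(=O)Cl (its atoms stand only in 8 and are lost again)
Why: Mesylation followed by SN2 displacement with the strongly nucleophilic hydride LiBHEt3 deoxygenates the primary benzylic position, and aryl bromides and aryl ethers do not react with this hydride at or below room temperature.

Step 6
Reactants: 9 1-bromo-4,5-dimethoxy-7-methylnaphthalene; 10 (2-ethoxy-2-oxoethyl)zinc bromide
Product: 11 ethyl 2-(4,5-dimethoxy-7-methylnaphthalen-1-yl)acetate
Conditions: Pd2(dba)3 (2 mol %), XPhos (8 mol %), THF, 60 °C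
Reagents that add atoms: none
Why: Negishi-type coupling of a Reformatsky reagent (palladium-catalysed α-arylation of an ester): zerovalent palladium inserts into the C–Br bond, the neutral zinc enolate transmetalates, and reductive elimination forms the aryl–CH2 bond that becomes C8'–C5, without the strong base that would cause Claisen self-condensation.

Step 7
Reactants: 11 ethyl 2-(4,5-dimethoxy-7-methylnaphthalen-1-yl)acetate
Product: 12 2-(4,5-dimethoxy-7-methylnaphthalen-1-yl)-N-methoxy-N-methylacetamide
Conditions: MeNH(OMe)·HCl, i-PrMgCl, THF, −20 to 0 °C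
Reagents that add atoms: N,O-dimethylhydroxylamine hydrochloride, CNOC.Cl
Why: Aminolysis of the ester by the magnesium amide of N,O-dimethylhydroxylamine gives the Weinreb amide, a standard transformation that tolerates enolisable arylacetates at low temperature.

**Fragment 2: chiral 3-acetylpiperidone**

Step 8
Reactants: 13 (S)-3-(tert-butoxycarbonylamino)butanoic acid
Product: 15 tert-butyl (S)-{4-[methoxy(methyl)amino]-4-oxobutan-2-yl}carbamate, via acyl imidazole 14 (not isolated)
Conditions: CDI, CH2Cl2, rt; then MeNH(OMe)·HCl, rt
Reagents that add atoms: N,O-dimethylhydroxylamine hydrochloride, CNOC.Cl; 1,1'-carbonyldiimidazole, O=C(n1ccnc1)n1ccnc1 (its imidazolyl group stands only in 14)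
Why: Carboxyl activation as the acyl imidazole and acyl substitution by the hydroxylamine give the Weinreb amide under near-neutral conditions that do not touch the stereocentre β to the carbonyl group.

Step 9
Reactants: 15 tert-butyl (S)-{4-[methoxy(methyl)amino]-4-oxobutan-2-yl}carbamate; 16 ethynylmagnesium bromide
Product: 17 tert-butyl (S)-(4-oxohex-5-yn-2-yl)carbamate
Conditions: 16 (3 equiv), THF, 0 °C; inverse quench into cold aq. NaHSO4
Reagents that add atoms: none
Why: Weinreb ketone synthesis: after deprotonation of the carbamate N–H the alkynyl Grignard reagent adds once, the chelated tetrahedral adduct survives until the acidic quench, and that quench keeps the released hydroxylamine protonated so that it cannot add to the ynone.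

Step 10
Reactants: 17 tert-butyl (S)-(4-oxohex-5-yn-2-yl)carbamate
Product: 19 (S)-2-methyl-2,3-dihydropyridin-4(1H)-one, via chlorovinyl ketone hydrochloride 18 (not isolated)
Conditions: 4 M HCl, dioxane, rt; evaporate; then K2CO3, MeOH, rt
Reagents that add atoms: hydrogen chloride, Cl (its chlorine stands only in 18 and leaves again)
Why: Acidolysis of the Boc group is accompanied by hydrochlorination of the ynone, and on neutralisation the free amine closes by intramolecular conjugate addition–elimination (6-endo) to the vinylogous amide, a known way from β-amino acids to 2,3-dihydro-4-pyridones that leaves the stereocentre untouched.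

Step 11
Reactants: 19 (S)-2-methyl-2,3-dihydropyridin-4(1H)-one
Product: 20 methyl (S)-2-methyl-4-oxo-3,4-dihydropyridine-1(2H)-carboxylate
Conditions: LiN(SiMe3)2, THF, −78 °C; then ClCO2Me
Reagents that add atoms: methyl chloroformate, COC(=O)Cl
Why: N-Acylation of the lithiated vinylogous amide with a chloroformate withdraws the nitrogen lone pair, which turns the ring into a competent Michael acceptor and installs the carbon that ends as the N-methyl group.

Step 12
Reactants: 20 methyl (S)-2-methyl-4-oxo-3,4-dihydropyridine-1(2H)-carboxylate; 21 acetaldehyde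
Product: 23 methyl (2R,6S)-3-(1-hydroxyethyl)-2,6-dimethyl-4-oxopiperidine-1-carboxylate (mixture at C3 and at the carbinol carbon), via lithium enolate 22 (not isolated)
Conditions: Me2CuLi (from MeLi and CuBr·SMe2), Et2O–THF, −78 °C; then 21, −78 °C; aq. NH4Cl
Reagents that add atoms: lithium dimethylcuprate, [Li+].C[Cu-]C (made in the flask from methyllithium, [Li]C, and CuBr·SMe2)
Why: Tandem cuprate conjugate addition–aldol reaction: allylic 1,3-strain with the carbamate holds the existing methyl group axial, and stereoelectronically preferred axial attack at the enone terminus places the new methyl group cis to it (this sets C1 of the target as R), while the enolate arises only on the side of the new centre and is trapped there by the aldehyde before it can equilibrate, which keeps the otherwise meso cis-piperidone chiral; the two further centres are erased in steps 13 and 15.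

Step 13
Reactants: 23 methyl (2R,6S)-3-(1-hydroxyethyl)-2,6-dimethyl-4-oxopiperidine-1-carboxylate
Product: 24 methyl (2R,6S)-3-acetyl-2,6-dimethyl-4-oxopiperidine-1-carboxylate (C3 epimers and enols)
Conditions: 2-iodoxybenzoic acid (IBX), EtOAc, 75 °C
Reagents that add atoms: none
Why: IBX oxidation of a β-hydroxy ketone to the β-diketone runs under neutral conditions, so retro-aldol cleavage, dehydration and β-elimination of the carbamate nitrogen are avoided, and the undefined centres collapse into one enolisable position.

**Union and endgame**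

Step 14
Reactants: 24 methyl (2R,6S)-3-acetyl-2,6-dimethyl-4-oxopiperidine-1-carboxylate; 12 2-(4,5-dimethoxy-7-methylnaphthalen-1-yl)-N-methoxy-N-methylacetamide
Product: 26 methyl (2R,6S)-3-[4-(4,5-dimethoxy-7-methylnaphthalen-1-yl)-3-oxobutanoyl]-2,6-dimethyl-4-oxopiperidine-1-carboxylate (C3 epimers and enols), via dilithium dienediolate 25 (not isolated)
Conditions: LiN(i-Pr)2 (2.2 equiv), THF, −78 to −30 °C; then 12, −78 to −30 °C; AcOH quench at −78 °C
Reagents that add atoms: none
Why: Terminal acylation of a 1,3-diketone dianion combined with the Weinreb ketone synthesis: the second deprotonation takes place at the unhindered acetyl CH3, this more basic carbon is the one that attacks the amide (bond C7–C6), and the chelated tetrahedral adduct holds back the acidic triketone until the quench so that it cannot protonate unreacted dianion.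

Step 15
Reactants: 26 methyl (2R,6S)-3-[4-(4,5-dimethoxy-7-methylnaphthalen-1-yl)-3-oxobutanoyl]-2,6-dimethyl-4-oxopiperidine-1-carboxylate
Product: 28 methyl (1R,3S)-5-(4,5-dimethoxy-7-methylnaphthalen-1-yl)-6,8-dihydroxy-1,3-dimethyl-3,4-dihydroisoquinoline-2(1H)-carboxylate, via aldol carbinol 27 (not isolated)
Conditions: DBU (2 equiv), degassed MeCN (0.02 M), Ar, 23 to 60 °C; then 1 M HCl
Reagents that add atoms: none
Why: DBU holds 26 as its β-diketonate and, in a small equilibrium share, removes a proton from C5, the only terminal CH2, which is acidified by both the C6 carbonyl and the naphthalene; this enolate adds to the piperidone carbonyl C4a (new bond C4a–C5) to give carbinol 27, and E1cB loss of water followed by keto–enol shifts, in which C8a gives up its hydrogen, delivers the resorcinol. The reaction type is the base-induced aldol condensation of a 1,3,5-triketone to a resorcinol, the laboratory model of polyketide folding (heptane-2,4,6-trione to orcinol). The one ring formed, the carbocycle C4a–C5–C6–C7–C8–C8a, closes in the 6-(enolendo)-exo-trig mode. No stereocentre is created: C8a becomes planar, C1 and C3 are spectators, and only the C5–C8' bond turns into a hindered axis, for which both senses are expected. Selectivity among the closure modes is needed and is secured by reversibility: attack of C4 on C6 gives a bicyclo[3.3.1] carbinol that cannot become an arene and reverts, four-membered closures are not viable, and the acid-driven O-closure to a γ-pyranone is shut off by working in base, so aromatisation drains the equilibria through 27. The carbamate removes the nitrogen lone pair that a retro-Mannich cleavage would need, and the stabilised enolate resting state disfavours β-elimination of nitrogen from C1 or C3, so the cis relationship should survive.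

Step 16
Reactants: 28 methyl (1R,3S)-5-(4,5-dimethoxy-7-methylnaphthalen-1-yl)-6,8-dihydroxy-1,3-dimethyl-3,4-dihydroisoquinoline-2(1H)-carboxylate
Product: 29 methyl (1R,3S)-5-(4,5-dimethoxy-7-methylnaphthalen-1-yl)-6,8-dimethoxy-1,3-dimethyl-3,4-dihydroisoquinoline-2(1H)-carboxylate
Conditions: MeI, K2CO3, DMF, rt
Reagents that add atoms: iodomethane, CI
Why: Double Williamson etherification of the two phenols; the carbamate nitrogen carries no proton, so only oxygen is alkylated.

Step 17
Reactants: 29 methyl (1R,3S)-5-(4,5-dimethoxy-7-methylnaphthalen-1-yl)-6,8-dimethoxy-1,3-dimethyl-3,4-dihydroisoquinoline-2(1H)-carboxylate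
Product: 30 (1R,3S)-5-(4,5-dimethoxy-7-methylnaphthalen-1-yl)-6,8-dimethoxy-1,2,3-trimethyl-1,2,3,4-tetrahydroisoquinoline
Conditions: LiAlH4, THF, reflux
Reagents that add atoms: none
Why: LiAlH4 reduces the methyl carbamate to the N-methyl amine, a standard carbamate-to-methylamine reduction that affects neither the aryl ethers nor the C1 and C3 centres.

**Compound list**

1 | 2-bromo-5-methoxybenzaldehyde | COc1ccc(Br)c(C=O)c1 | starting material
2 | diethyl succinate | CCOC(=O)CCC(=O)OCC | starting material
3 | (E)-4-(2-bromo-5-methoxyphenyl)-3-(ethoxycarbonyl)but-3-enoic acid | CCOC(=O)/C(CC(=O)O)=C/c1cc(OC)ccc1Br | intermediate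
4 | ethyl 8-bromo-4-hydroxy-5-methoxynaphthalene-2-carboxylate (free naphthol) | CCOC(=O)c1cc(O)c2c(OC)ccc(Br)c2c1 | intermediate
5 | ethyl 4-acetoxy-8-bromo-5-methoxynaphthalene-2-carboxylate | CCOC(=O)c1cc(OC(C)=O)c2c(OC)ccc(Br)c2c1 | intermediate
6 | 5-bromo-3-(hydroxymethyl)-8-methoxynaphthalen-1-ol | OCc1cc(O)c2c(OC)ccc(Br)c2c1 | intermediate
7 | (8-bromo-4,5-dimethoxynaphthalen-2-yl)methanol | OCc1cc(OC)c2c(OC)ccc(Br)c2c1 | intermediate
8 | (8-bromo-4,5-dimethoxynaphthalen-2-yl)methyl methanesulfonate (benzylic mesylate) | CS(=O)(=O)OCc1cc(OC)c2c(OC)ccc(Br)c2c1 | intermediate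
9 | 1-bromo-4,5-dimethoxy-7-methylnaphthalene | Cc1cc(OC)c2c(OC)ccc(Br)c2c1 | intermediate
10 | (2-ethoxy-2-oxoethyl)zinc bromide | CCOC(=O)C[Zn]Br | starting material
11 | ethyl 2-(4,5-dimethoxy-7-methylnaphthalen-1-yl)acetate | CCOC(=O)Cc1ccc(OC)c2c(OC)cc(C)cc12 | intermediate
12 | 2-(4,5-dimethoxy-7-methylnaphthalen-1-yl)-N-methoxy-N-methylacetamide | CON(C)C(=O)Cc1ccc(OC)c2c(OC)cc(C)cc12 | intermediate
13 | (S)-3-(tert-butoxycarbonylamino)butanoic acid | C[C@H](NC(=O)OC(C)(C)C)CC(=O)O | starting material
14 | tert-butyl (S)-[4-(imidazol-1-yl)-4-oxobutan-2-yl]carbamate (acyl imidazole) | C[C@H](NC(=O)OC(C)(C)C)CC(=O)n1ccnc1 | intermediate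
15 | tert-butyl (S)-{4-[methoxy(methyl)amino]-4-oxobutan-2-yl}carbamate | C[C@H](NC(=O)OC(C)(C)C)CC(=O)N(C)OC | intermediate
16 | ethynylmagnesium bromide | C#C[Mg]Br | starting material
17 | tert-butyl (S)-(4-oxohex-5-yn-2-yl)carbamate | C[C@H](NC(=O)OC(C)(C)C)CC(=O)C#C | intermediate
18 | (S)-5-amino-1-chlorohex-1-en-3-one hydrochloride (chlorovinyl ketone hydrochloride) | C[C@H](N)CC(=O)C=CCl.Cl | intermediate
19 | (S)-2-methyl-2,3-dihydropyridin-4(1H)-one | C[C@H]1CC(=O)C=CN1 | intermediate
20 | methyl (S)-2-methyl-4-oxo-3,4-dihydropyridine-1(2H)-carboxylate | C[C@H]1CC(=O)C=CN1C(=O)OC | intermediate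
21 | acetaldehyde | CC=O | starting material
22 | lithium (2R,6S)-1-(methoxycarbonyl)-2,6-dimethyl-1,2,5,6-tetrahydropyridin-4-olate (lithium enolate) | C[C@H]1N(C(=O)OC)[C@@H](C)CC([O-])=C1.[Li+] | intermediate
23 | methyl (2R,6S)-3-(1-hydroxyethyl)-2,6-dimethyl-4-oxopiperidine-1-carboxylate | C[C@H]1N(C(=O)OC)[C@@H](C)CC(=O)C1C(C)O | intermediate
24 | methyl (2R,6S)-3-acetyl-2,6-dimethyl-4-oxopiperidine-1-carboxylate | C[C@H]1N(C(=O)OC)[C@@H](C)CC(=O)C1C(C)=O | intermediate
25 | dilithium dienediolate of 24 (deprotonated at C3 and at the acetyl CH3) | C[C@H]1N(C(=O)OC)[C@@H](C)CC([O-])=C1C([O-])=C.[Li+].[Li+] | intermediate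
26 | methyl (2R,6S)-3-[4-(4,5-dimethoxy-7-methylnaphthalen-1-yl)-3-oxobutanoyl]-2,6-dimethyl-4-oxopiperidine-1-carboxylate | C[C@H]1N(C(=O)OC)[C@@H](C)CC(=O)C1C(=O)CC(=O)Cc1ccc(OC)c2c(OC)cc(C)cc12 | intermediate
27 | methyl (1R,3S)-5-(4,5-dimethoxy-7-methylnaphthalen-1-yl)-4a-hydroxy-1,3-dimethyl-6,8-dioxooctahydroisoquinoline-2(1H)-carboxylate (aldol carbinol) | C[C@H]1N(C(=O)OC)[C@@H](C)CC2(O)C1C(=O)CC(=O)C2c1ccc(OC)c2c(OC)cc(C)cc12 | intermediate
28 | methyl (1R,3S)-5-(4,5-dimethoxy-7-methylnaphthalen-1-yl)-6,8-dihydroxy-1,3-dimethyl-3,4-dihydroisoquinoline-2(1H)-carboxylate | C[C@H]1N(C(=O)OC)[C@@H](C)Cc2c(-c3ccc(OC)c4c(OC)cc(C)cc34)c(O)cc(O)c21 | intermediate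
29 | methyl (1R,3S)-5-(4,5-dimethoxy-7-methylnaphthalen-1-yl)-6,8-dimethoxy-1,3-dimethyl-3,4-dihydroisoquinoline-2(1H)-carboxylate | C[C@H]1N(C(=O)OC)[C@@H](C)Cc2c(-c3ccc(OC)c4c(OC)cc(C)cc34)c(OC)cc(OC)c21 | intermediate
30 | (1R,3S)-5-(4,5-dimethoxy-7-methylnaphthalen-1-yl)-6,8-dimethoxy-1,2,3-trimethyl-1,2,3,4-tetrahydroisoquinoline | COc1cc(OC)c2c(c1-c1ccc(OC)c3c(OC)cc(C)cc13)C[C@H](C)N(C)[C@@H]2C | target

**Totals**

- Total step count: 17.
- Longest linear sequence: 11 steps (steps 1–7, then 14–17).
- The piperidone branch contributes 6 steps before the union.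

**Steps most likely to fail**

Step 15. The C–C closure may be too slow, because the accepting carbonyl C4a is largely masked in the β-diketonate and C5 is crowded by the naphthalene. Long exposure to base would then allow β-elimination and re-addition of the carbamate nitrogen (erosion of the cis relationship) or retro-Claisen cleavage of the chain. The fallback sets out from 9 and comes back at 29; it makes the arene first and the biaryl bond last. Bromine–lithium exchange on 9 (n-BuLi, THF, −78 °C), B(OMe)3 and acidic work-up should give (4,5-dimethoxy-7-methylnaphthalen-1-yl)boronic acid F1. Separately, 3,5-dimethoxyphenylmagnesium bromide opens commercial tert-butyl (S)-4-methyl-1,2,3-oxathiazolidine-3-carboxylate 2,2-dioxide at its CH2 group (CuBr·SMe2 catalyst, THF; then aqueous citric acid to hydrolyse the N-sulfate). This should give tert-butyl (S)-[1-(3,5-dimethoxyphenyl)propan-2-yl]carbamate F2. HCl in dioxane followed by Ac2O and Et3N gives (S)-N-[1-(3,5-dimethoxyphenyl)propan-2-yl]acetamide F3. Bischler–Napieralski cyclisation (POCl3, MeCN, reflux) gives (S)-6,8-dimethoxy-1,3-dimethyl-3,4-dihydroisoquinoline F4. NaBH4 in MeOH, which is known to favour the cis-1,3-dimethyl series, gives (1R,3S)-6,8-dimethoxy-1,3-dimethyl-1,2,3,4-tetrahydroisoquinoline F5. ClCO2Me and Et3N give methyl (1R,3S)-6,8-dimethoxy-1,3-dimethyl-3,4-dihydroisoquinoline-2(1H)-carboxylate F6. NBS in CH2Cl2 brominates C5, which is para to the 8-methoxy group and less crowded than C7, to give methyl (1R,3S)-5-bromo-6,8-dimethoxy-1,3-dimethyl-3,4-dihydroisoquinoline-2(1H)-carboxylate F7. Suzuki–Miyaura coupling of F1 with F7 (Pd2(dba)3, SPhos, K3PO4, toluene–water, 100 °C) then gives 29.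

Step 14. Proton transfer from the acidic naphthyl-CH2 group of the amide to the dianion may outrun C–C bond formation and simply return both partners. The fallback sets out from 12 (with 24) and comes back at 26; it uses a far more electrophilic partner at the aldehyde oxidation level. Reduction of 12 with i-Bu2AlH (THF, −78 °C) should give 2-(4,5-dimethoxy-7-methylnaphthalen-1-yl)acetaldehyde F8. This is used at once in an aldol addition with dianion 25 at −78 °C to give methyl (2R,6S)-3-[4-(4,5-dimethoxy-7-methylnaphthalen-1-yl)-3-hydroxybutanoyl]-2,6-dimethyl-4-oxopiperidine-1-carboxylate F9. Oxidation of the secondary alcohol with IBX in EtOAc gives 26.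

Step 12. The cuprate may add sluggishly to the vinylogous imide, or proton exchange may move the enolate to the other α-carbon before the aldol reaction. Because the unsubstituted cis-ketone is meso, the second process erodes enantiopurity. The fallback sets out from 20 and comes back at 23. The cuprate addition is run in the presence of Me3SiCl, which accelerates the addition and captures the enolate at the moment it forms. The product is the isolable methyl (2R,6S)-2,6-dimethyl-4-(trimethylsilyloxy)-5,6-dihydropyridine-1(2H)-carboxylate F10, in which the position of the double bond is covalently fixed. A Mukaiyama aldol reaction of F10 with 21 (BF3·OEt2, CH2Cl2, −78 °C) then gives 23.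

**Further compounds**

F1 | step 15 | (4,5-dimethoxy-7-methylnaphthalen-1-yl)boronic acid | Cc1cc(OC)c2c(OC)ccc(B(O)O)c2c1
F2 | step 15 | tert-butyl (S)-[1-(3,5-dimethoxyphenyl)propan-2-yl]carbamate | C[C@H](NC(=O)OC(C)(C)C)Cc1cc(OC)cc(OC)c1
F3 | step 15 | (S)-N-[1-(3,5-dimethoxyphenyl)propan-2-yl]acetamide | C[C@H](NC(C)=O)Cc1cc(OC)cc(OC)c1
F4 | step 15 | (S)-6,8-dimethoxy-1,3-dimethyl-3,4-dihydroisoquinoline | CC1=N[C@@H](C)Cc2cc(OC)cc(OC)c21
F5 | step 15 | (1R,3S)-6,8-dimethoxy-1,3-dimethyl-1,2,3,4-tetrahydroisoquinoline | C[C@H]1N[C@@H](C)Cc2cc(OC)cc(OC)c21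
F6 | step 15 | methyl (1R,3S)-6,8-dimethoxy-1,3-dimethyl-3,4-dihydroisoquinoline-2(1H)-carboxylate | C[C@H]1N(C(=O)OC)[C@@H](C)Cc2cc(OC)cc(OC)c21
F7 | step 15 | methyl (1R,3S)-5-bromo-6,8-dimethoxy-1,3-dimethyl-3,4-dihydroisoquinoline-2(1H)-carboxylate | C[C@H]1N(C(=O)OC)[C@@H](C)Cc2c(Br)c(OC)cc(OC)c21
F8 | step 14 | 2-(4,5-dimethoxy-7-methylnaphthalen-1-yl)acetaldehyde | O=CCc1ccc(OC)c2c(OC)cc(C)cc12
F9 | step 14 | methyl (2R,6S)-3-[4-(4,5-dimethoxy-7-methylnaphthalen-1-yl)-3-hydroxybutanoyl]-2,6-dimethyl-4-oxopiperidine-1-carboxylate | C[C@H]1N(C(=O)OC)[C@@H](C)CC(=O)C1C(=O)CC(O)Cc1ccc(OC)c2c(OC)cc(C)cc12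
F10 | step 12 | methyl (2R,6S)-2,6-dimethyl-4-(trimethylsilyloxy)-5,6-dihydropyridine-1(2H)-carboxylate | C[C@H]1N(C(=O)OC)[C@@H](C)CC(O[Si](C)(C)C)=C1
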